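**Strategy.** Irisoquin is treated as a masked 4-methoxyphenol whose single carbocycle is assembled in one operation. The feature exploited is the quinone ring itself: carbonyl carbon C1 sits between C2 (OH) and C6 (H) and can come from a CO ligand, the C2–C3 pair (oxygen plus octadecyl) from an O-protected ynol ether, and C4–C5–C6 (carbonyl, methoxy, CH) from a 1-methoxyvinyl methoxycarbene on zerovalent chromium. A Dötz benzannulation forges C3–C4, C1–C2 and C1–C6 and delivers the fully substituted arene with the C1 and C4 oxygens para. The precursors are carbene complex 5 and 1-tert-butoxyicos-1-yne 13; oxidative demethylation and acidolysis finish the synthesis.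

Key step: step 4

Remark: ring atoms carry the quinone numbering C1 (C=O beside C–OH), C2 (OH), C3 (octadecyl), C4 (C=O), C5 (OMe), C6 (H), and the phenol keeps it. The E geometry drawn for 9 is assumed from anti addition and has no bearing on the route. The SMILES of 14 shows the arene and the Cr(CO)3 fragment as separate parts because hexahapto bonding cannot be drawn.

**Step 1**
Reactants: 1 methyl vinyl ether; 2 chromium hexacarbonyl, Cr(CO)6
Product: 5 pentacarbonyl(1,2-dimethoxyprop-2-en-1-ylidene)chromium, via 1-methoxyvinyllithium 3 (not isolated), via lithium pentacarbonyl(2-methoxyacryloyl)chromate 4 (not isolated)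
Conditions: t-BuLi, THF, −78 → −5 °C; 2, Et2O, −78 °C → rt; solvent swap, then Me3OBF4, CH2Cl2, 0 °C
Reagents that add atoms: trimethyloxonium tetrafluoroborate, C[O+](C)C.F[B-](F)(F)F
Why: Fischer carbene synthesis, in which α-lithiation of the vinyl ether gives 3, addition to a CO ligand of Cr(CO)6 gives acylate 4, and O-methylation by the oxonium salt under anhydrous conditions should give the alkoxycarbene complex without hydrolysing its enol ether.

**Step 2**
Reactants: 6 trichloroethylene; 7 potassium tert-butoxide, KOtBu (1.1 equiv)
Product: 9 (E)-1-tert-butoxy-1,2-dichloroethene, via dichloroacetylene 8 (not isolated)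
Conditions: THF, −50 °C → rt
Reagents that add atoms: none
Why: Elimination–addition, in which the base dehydrochlorinates 6 to the transient chloroalkyne 8 and tert-butoxide then adds across it in anti fashion, the standard entry to 1,2-dichlorovinyl ethers.

**Step 3**
Reactants: 9 (E)-1-tert-butoxy-1,2-dichloroethene; 10 1-iodooctadecane (limiting, 0.8 equiv)
Product: 13 1-tert-butoxyicos-1-yne, via 1-tert-butoxy-2-chloroethyne 11 (not isolated), via lithium tert-butoxyacetylide 12 (not isolated)
Conditions: n-BuLi (2.1 equiv), THF, −78 → −40 °C; then 10, HMPA, −40 °C → rt; Et3N-deactivated silica, no heating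
Reagents that add atoms: none
Why: n-BuLi dehydrochlorinates 9 to 11 and then effects chlorine–lithium exchange to acetylide 12, whose SN2 alkylation by a primary iodide in the presence of HMPA is the established route to 1-alkoxy-1-alkynes.

**Step 4**
Reactants: 5 pentacarbonyl(1,2-dimethoxyprop-2-en-1-ylidene)chromium; 13 1-tert-butoxyicos-1-yne (1.2 equiv, added slowly)
Product: 15 2-tert-butoxy-4,5-dimethoxy-3-octadecylphenol, via arene–Cr(CO)3 complex 14 (not isolated)
Conditions: THF (0.05 M), 45 °C, Ar, 16 h; then air, Et2O, rt
Reagents that add atoms: none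
Why: Dötz benzannulation: loss of one CO from 5 opens a site for the ynol ether, which inserts into the Cr=C bond so that its nucleophilic, alkyl-bearing carbon bonds to the carbene carbon (C3–C4) and the tert-butoxy-bearing carbon becomes the new carbene centre; CO insertion (C1–C2) then gives a chromium-bound dienylketene. The single ring, the six-membered carbocycle, closes by 6π electrocyclisation of that dienylketene (C1–C6), and tautomerisation of the cyclohexadienone gives the phenol as its Cr(CO)3 complex 14, from which air releases 15. The closest known chemistry is the benzannulation of aryl, furyl and alkenyl alkoxycarbene complexes of zerovalent chromium with internal alkynes, including 1-alkoxy-1-alkynes, which place the alkoxy group beside the phenolic carbon. No stereocentre is formed. The selectivity that matters is regiochemical (tert-butoxy at C2, octadecyl at C3), and both the steric demand of the tert-butoxy group and the polarisation of the ynol ether push that way, while the alkenyl carbene, chromium and an ether solvent favour phenol over five-membered products. The bath is held at 45 °C because tert-butyl ynol ethers lose isobutene by a retro-ene path on stronger heating.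

**Step 5**
Reactants: 15 2-tert-butoxy-4,5-dimethoxy-3-octadecylphenol
Product: 16 2-tert-butoxy-5-methoxy-3-octadecyl-1,4-benzoquinone
Conditions: (NH4)2Ce(NO3)6 (2.2 equiv), MeCN/H2O, 0 °C, 15 min
Reagents that add atoms: water, O
Why: Oxidative demethylation of a para-methoxyphenol by tetravalent cerium, in which two one-electron oxidations give a phenoxonium ion, water adds at the methoxy-bearing para carbon C4 and methanol is lost, so the para-quinone should form while the C5 methoxy and C2 tert-butoxy groups survive the brief cold exposure.

**Step 6**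
Reactants: 16 2-tert-butoxy-5-methoxy-3-octadecyl-1,4-benzoquinone
Product: 17 irisoquin (2-hydroxy-5-methoxy-3-octadecyl-1,4-benzoquinone)
Conditions: TFA, CH2Cl2, 0 °C → rt
Reagents that add atoms: none
Why: Acidolysis of the tert-butyl vinylogous ester by an E1 pathway (tert-butyl cation lost as isobutene) should free the C2 hydroxyl, while the methyl vinylogous ester at C5 cannot ionise and is not hydrolysed in anhydrous acid.

**Compound list**
1 | methyl vinyl ether | COC=C | starting material
2 | chromium hexacarbonyl, Cr(CO)6 | O=C=[Cr](=C=O)(=C=O)(=C=O)(=C=O)=C=O | starting material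
3 | 1-methoxyvinyllithium | [Li]C(=C)OC | intermediate
4 | lithium pentacarbonyl(2-methoxyacryloyl)chromate | [Li+].[O-]C(C(OC)=C)=[Cr](=C=O)(=C=O)(=C=O)(=C=O)=C=O | intermediate
5 | pentacarbonyl(1,2-dimethoxyprop-2-en-1-ylidene)chromium | COC(C(OC)=C)=[Cr](=C=O)(=C=O)(=C=O)(=C=O)=C=O | intermediate
6 | trichloroethylene | ClC=C(Cl)Cl | starting material
7 | potassium tert-butoxide, KOtBu | CC(C)(C)[O-].[K+] | starting material
8 | dichloroacetylene | ClC#CCl | intermediate
9 | (E)-1-tert-butoxy-1,2-dichloroethene | CC(C)(C)O/C(Cl)=C\Cl | intermediate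
10 | 1-iodooctadecane | CCCCCCCCCCCCCCCCCCI | starting material
11 | 1-tert-butoxy-2-chloroethyne | CC(C)(C)OC#CCl | intermediate
12 | lithium tert-butoxyacetylide, LiC≡COt-Bu | [Li]C#COC(C)(C)C | intermediate
13 | 1-tert-butoxyicos-1-yne | CCCCCCCCCCCCCCCCCCC#COC(C)(C)C | intermediate
14 | tricarbonyl(η6-2-tert-butoxy-4,5-dimethoxy-3-octadecylphenol)chromium | CCCCCCCCCCCCCCCCCCc1c(OC)c(OC)cc(O)c1OC(C)(C)C.O=C=[Cr](=C=O)=C=O | intermediate
15 | 2-tert-butoxy-4,5-dimethoxy-3-octadecylphenol | CCCCCCCCCCCCCCCCCCc1c(OC)c(OC)cc(O)c1OC(C)(C)C | intermediate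
16 | 2-tert-butoxy-5-methoxy-3-octadecyl-1,4-benzoquinone | CCCCCCCCCCCCCCCCCCC1=C(OC(C)(C)C)C(=O)C=C(OC)C1=O | intermediate
17 | irisoquin, 2-hydroxy-5-methoxy-3-octadecyl-1,4-benzoquinone | CCCCCCCCCCCCCCCCCCC1=C(O)C(=O)C=C(OC)C1=O | target

**Totals**
Total step count: 6. Longest linear sequence: 5 steps (steps 2, 3, 4, 5, 6); the carbene branch (step 1) joins at step 4.

**Steps most likely to fail**

1. Step 4. After alkyne insertion the oxygen-stabilised dienylcarbene may be slow to insert CO, so the sequence can stall at the insertion stage or divert to five-membered-ring formation or oligomerisation of the electron-rich alkyne. Retro-ene fragmentation of the ynol ether sets in if the temperature drifts upward.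
Fallback (no benzannulation; the ring is bought and the chain attached by directed lithiation): setting out from 10, commercial 1,2,4,5-tetramethoxybenzene is lithiated with n-BuLi/TMEDA in THF to (2,3,5,6-tetramethoxyphenyl)lithium F1 and alkylated with 10 to give 1,2,4,5-tetramethoxy-3-octadecylbenzene F2. Oxidation with (NH4)2Ce(NO3)6 in aqueous MeCN should give 2,5-dimethoxy-3-octadecyl-1,4-benzoquinone F3. Partial hydrolysis with aqueous HClO4 in dioxane is expected to cleave preferentially the C2 methoxy group, which the neighbouring chain twists out of conjugation, and returns to the route at target 17. Any regioisomeric hydrolysis product would have to be separated.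

2. Step 3. The SN2 alkylation of the alkoxyacetylide by a long-chain iodide may be sluggish and accompanied by elimination, and the acid- and heat-sensitive ynol ether may decompose during isolation.
Fallback (C–O bond formed on a preformed C20 alkyne, with a thermally robust silyl group in place of tert-butyl): setting out from 10, displacement with LiC≡CH·H2NCH2CH2NH2 in DMSO should give icos-1-yne F4. Deprotonation with n-BuLi gives lithium icos-1-ynide F5, oxidation with LiOOt-Bu (from t-BuOOH and LiN(SiMe3)2) gives lithium icos-1-yn-1-olate F6, and O-silylation with i-Pr3SiOTf gives 1-(triisopropylsilyloxy)icos-1-yne F7. Under the conditions of step 4 with 5 this should give, through the arene–Cr(CO)3 complex F8, 4,5-dimethoxy-3-octadecyl-2-(triisopropylsilyloxy)phenol F9. Oxidation with (NH4)2Ce(NO3)6 then gives 5-methoxy-3-octadecyl-2-(triisopropylsilyloxy)-1,4-benzoquinone F10, and aqueous HF in MeCN returns to the route at target 17.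

3. Step 5. At the phenoxonium stage the tert-butyl group may be expelled before water attacks C4, which opens an ortho-quinone pathway, and the strongly acidic aqueous oxidant may cause premature deprotection.
Fallback (buffered, water-free two-electron oxidation to an isolable ketal, followed by one acid step that unmasks everything): setting out from 15, PhI(OAc)2 with NaHCO3 in MeOH at 0 °C should give the quinone monoketal 2-tert-butoxy-4,4,5-trimethoxy-3-octadecylcyclohexa-2,5-dien-1-one F11 by methanol capture at C4. Aqueous TFA in CH2Cl2 then hydrolyses the ketal and removes the tert-butyl group in one operation, returning to the route at target 17.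

**Further compounds**
F1 | step 4 | (2,3,5,6-tetramethoxyphenyl)lithium | [Li]c1c(OC)c(OC)cc(OC)c1OC
F2 | step 4 | 1,2,4,5-tetramethoxy-3-octadecylbenzene | CCCCCCCCCCCCCCCCCCc1c(OC)c(OC)cc(OC)c1OC
F3 | step 4 | 2,5-dimethoxy-3-octadecyl-1,4-benzoquinone | CCCCCCCCCCCCCCCCCCC1=C(OC)C(=O)C=C(OC)C1=O
F4 | step 3 | icos-1-yne | CCCCCCCCCCCCCCCCCCC#C
F5 | step 3 | lithium icos-1-ynide | CCCCCCCCCCCCCCCCCCC#C[Li]
F6 | step 3 | lithium icos-1-yn-1-olate | CCCCCCCCCCCCCCCCCCC#C[O-].[Li+]
F7 | step 3 | 1-(triisopropylsilyloxy)icos-1-yne | CCCCCCCCCCCCCCCCCCC#CO[Si](C(C)C)(C(C)C)C(C)C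
F8 | step 3 | tricarbonyl(η6-4,5-dimethoxy-3-octadecyl-2-(triisopropylsilyloxy)phenol)chromium | CCCCCCCCCCCCCCCCCCc1c(OC)c(OC)cc(O)c1O[Si](C(C)C)(C(C)C)C(C)C.O=C=[Cr](=C=O)=C=O
F9 | step 3 | 4,5-dimethoxy-3-octadecyl-2-(triisopropylsilyloxy)phenol | CCCCCCCCCCCCCCCCCCc1c(OC)c(OC)cc(O)c1O[Si](C(C)C)(C(C)C)C(C)C
F10 | step 3 | 5-methoxy-3-octadecyl-2-(triisopropylsilyloxy)-1,4-benzoquinone | CCCCCCCCCCCCCCCCCCC1=C(O[Si](C(C)C)(C(C)C)C(C)C)C(=O)C=C(OC)C1=O
F11 | step 5 | 2-tert-butoxy-4,4,5-trimethoxy-3-octadecylcyclohexa-2,5-dien-1-one | CCCCCCCCCCCCCCCCCCC1=C(OC(C)(C)C)C(=O)C=C(OC)C1(OC)OC
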